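## Retrosynthetic overview
1. Aryl ketone C–C bond: Weinreb amide of the (R)-2-aryloxypropionic acid plus 3,4,5-trimethoxyphenyl Grignard. The ketone is unveiled last, so the labile α-centre never meets base.
2. Cinnamyl alcohol arm: Stille coupling of the aryl bromide with (E)-Bu3SnCH=CHCH2OH, with no protecting group.
3. C8–O bond and stereocentre: catalytic enantioselective [4+2] of the propionyl chloride-derived ammonium enolate with 5-bromo-3-methoxy-o-benzoquinone, where oxygen is the electrophile. The lactone is opened in the same flask and the freed OH is re-methylated.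
4. o-Quinone: oxidative dearomatisation with loss of one OMe from mirror-symmetric 4-bromosyringol, which comes from syringol.
5. Rings: both arenes are bought. Only a transient 1,4-benzodioxin-2-one ring forms in step 3, and it is opened again in that step.

Assumption: the target is (R) by CIP analysis, and O-benzoylquinidine is taken to expose the re face of the enolate Cα, giving (R); if the first run gives (S), the pseudo-enantiomer O-benzoylquinine is used and nothing else changes.

## Route

Step 1
Reactants: 1 2,6-dimethoxyphenol (syringol)
Product: 2 4-bromo-2,6-dimethoxyphenol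
Conditions: NBS (1.0 equiv), NaH (1 mol %), MeOH (cat.), CHCl3, −45 °C → rt
Reagents that add atoms: N-bromosuccinimide, O=C1CCC(=O)N1Br
Why: Electrophilic aromatic bromination, in which the OH is the strongest donor and, with both ortho positions blocked, steers Br+ to the para carbon, so the product keeps the mirror symmetry used in step 2.

Step 2
Reactants: 2 4-bromo-2,6-dimethoxyphenol
Product: 3 5-bromo-3-methoxycyclohexa-3,5-diene-1,2-dione (5-bromo-3-methoxy-o-benzoquinone)
Conditions: IBX (1.1 equiv), DMF, rt, 1 h, dark; cold aq NaHCO3 wash, dried, evaporated below 25 °C, used at once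
Reagents that add atoms: IBX (2-iodoxybenzoic acid), O=C1OI(=O)(O)c2ccccc12
Why: IBX ortho-oxygenation with oxidative demethylation of a 2-methoxyphenol (oxidative dearomatisation), in which the phenol binds to I(V), the oxo ligand is delivered intramolecularly to one of the two equivalent OMe-bearing ortho carbons and the mixed ketal expels MeOH, which removes both aromaticity and mirror symmetry, makes the former phenol oxygen electrophilic and avoids ipso attack at the para C–Br.

Step 3
Reactants: 3 5-bromo-3-methoxy-o-benzoquinone; 4 propionyl chloride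
Product: 7 (2R)-2-(4-bromo-2-hydroxy-6-methoxyphenoxy)-N-methoxy-N-methylpropanamide, via methylketene 5 (not isolated), via (3R)-7-bromo-5-methoxy-3-methyl-1,4-benzodioxin-2(3H)-one 6 (not isolated)
Conditions: 4 (1.2 equiv, slow addition), O-benzoylquinidine (10 mol %), iPr2NEt (1.2 equiv), THF, −78 → −30 °C; then MeNH(OMe)·HCl (3 equiv), iPr2NEt (3 equiv), DMAP (10 mol %), → rt
Reagents that add atoms: N,O-dimethylhydroxylamine hydrochloride, CNOC.Cl
Why: Proposed new method: the closest known reaction is the cinchona-catalysed enantioselective [4+2] cycloaddition of ketene (ammonium) enolates with perhalogenated o-quinones (≥90% ee, driven by rearomatisation), extended here to a monohalogenated methoxy-o-quinone; O-benzoylquinidine converts methylketene into a (Z)-ammonium enolate whose open re face bonds through Cα to a quinone oxygen and so sets (R), the freed phenoxide closes the lactone and releases the catalyst, Cα should go to O-2 because the 3-OMe and 5-Br lone pairs are conjugated with C1=O (leaving the LUMO mainly on C2=O) and because the O-1 phenoxide, meta to OMe and Br, is the better stabilised anion, and the aryl-ester lactone 6 is then aminolysed in the same flask without touching the stereocentre.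

Step 4
Reactants: 7 (2R)-2-(4-bromo-2-hydroxy-6-methoxyphenoxy)-N-methoxy-N-methylpropanamide
Product: 8 (2R)-2-(4-bromo-2,6-dimethoxyphenoxy)-N-methoxy-N-methylpropanamide
Conditions: MeI (1.5 equiv), K2CO3 (1.5 equiv), acetone, rt
Reagents that add atoms: iodomethane, CI
Why: Williamson ether synthesis on the only acidic OH restores the 2,6-dimethoxy pattern (one 6H OMe singlet and one 2H ArH singlet confirm the regiochemistry of step 3), and the amide α-H is too weakly acidic for K2CO3 to epimerise it.

Step 5
Reactants: 8 (2R)-2-(4-bromo-2,6-dimethoxyphenoxy)-N-methoxy-N-methylpropanamide; 9 (E)-3-(tributylstannyl)prop-2-en-1-ol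
Product: 10 (2R)-2-{4-[(E)-3-hydroxyprop-1-en-1-yl]-2,6-dimethoxyphenoxy}-N-methoxy-N-methylpropanamide
Conditions: Pd(PPh3)4 (5 mol %), toluene, 105 °C
Reagents that add atoms: none
Why: Migita–Kosugi–Stille coupling, in which oxidative addition into the unhindered C–Br bond and transmetalation of the vinylstannane with retention give the (E)-cinnamyl alcohol without a protecting group, and neutral conditions at the amide oxidation level leave the stereocentre untouched.

Step 6
Reactants: 10 (2R)-2-{4-[(E)-3-hydroxyprop-1-en-1-yl]-2,6-dimethoxyphenoxy}-N-methoxy-N-methylpropanamide; 11 5-bromo-1,2,3-trimethoxybenzene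
Product: 13 (2R)-2-{4-[(E)-3-hydroxyprop-1-en-1-yl]-2,6-dimethoxyphenoxy}-1-(3,4,5-trimethoxyphenyl)propan-1-one (CNP0171423.1), via 3,4,5-trimethoxyphenylmagnesium bromide 12 (not isolated)
Conditions: 11, Mg, I2 (cat.), THF, reflux; 12 (2.5 equiv) added to 10, THF, −20 → 0 °C; sat. aq NH4Cl, 0 °C
Reagents that add atoms: none
Why: Weinreb ketone synthesis, in which the first equivalent of 12 deprotonates the OH, the second adds to give a chelated tetrahedral magnesium adduct that cannot over-add, and the configurationally labile α-aryloxy ketone is released only in the cold, weakly acidic quench, so (R) is retained.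

## Compound list
1 | 2,6-dimethoxyphenol (syringol) | COc1cccc(OC)c1O | starting material
2 | 4-bromo-2,6-dimethoxyphenol | COc1cc(Br)cc(OC)c1O | intermediate
3 | 5-bromo-3-methoxycyclohexa-3,5-diene-1,2-dione | COC1=CC(Br)=CC(=O)C1=O | intermediate
4 | propionyl chloride | CCC(=O)Cl | starting material
5 | methylketene (prop-1-en-1-one) | CC=C=O | intermediate
6 | (3R)-7-bromo-5-methoxy-3-methyl-1,4-benzodioxin-2(3H)-one | C[C@H]1Oc2c(OC)cc(Br)cc2OC1=O | intermediate
7 | (2R)-2-(4-bromo-2-hydroxy-6-methoxyphenoxy)-N-methoxy-N-methylpropanamide | C[C@@H](Oc1c(O)cc(Br)cc1OC)C(=O)N(C)OC | intermediate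
8 | (2R)-2-(4-bromo-2,6-dimethoxyphenoxy)-N-methoxy-N-methylpropanamide | C[C@@H](Oc1c(OC)cc(Br)cc1OC)C(=O)N(C)OC | intermediate
9 | (E)-3-(tributylstannyl)prop-2-en-1-ol | CCCC[Sn](CCCC)(CCCC)/C=C/CO | starting material
10 | (2R)-2-{4-[(E)-3-hydroxyprop-1-en-1-yl]-2,6-dimethoxyphenoxy}-N-methoxy-N-methylpropanamide | C[C@@H](Oc1c(OC)cc(/C=C/CO)cc1OC)C(=O)N(C)OC | intermediate
11 | 5-bromo-1,2,3-trimethoxybenzene | COc1cc(Br)cc(OC)c1OC | starting material
12 | 3,4,5-trimethoxyphenylmagnesium bromide | COc1cc([Mg]Br)cc(OC)c1OC | intermediate
13 | (2R)-2-{4-[(E)-3-hydroxyprop-1-en-1-yl]-2,6-dimethoxyphenoxy}-1-(3,4,5-trimethoxyphenyl)propan-1-one | COc1cc(C(=O)[C@@H](C)Oc2c(OC)cc(/C=C/CO)cc2OC)cc(OC)c1OC | target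

## Step count and risks
Total steps: 6. Longest linear sequence: 6 (1 → 2 → 3 → 7 → 8 → 10 → 13). Compounds 4, 9 and 11 are bought, and 12 is made in the flask.

**Step 3 (highest risk).**
- Quinone 3 is far less electrophilic than perhalogenated o-quinones.
- The enolate may attack carbon (C4 or C6, giving α-arylation) or the other oxygen.
- The amines may add at C–Br.
- Fallback: drop the electrophilic-oxygen logic and make the C–O bond by SN2 with inversion, setting out from 2 and coming back at 8.
- Ethyl (S)-lactate is converted with MeNH(OMe)·HCl and iPrMgCl (THF, −20 °C) into (S)-2-hydroxy-N-methoxy-N-methylpropanamide F1.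
- A Mitsunobu reaction of F1 with phenol 2 (PPh3, DIAD, THF, 0 °C → rt) then gives (R)-8 directly.

**Step 2.**
- Quinone 3 may lose bromine. This can happen by ipso attack or by hydrolysis of the vinylogous acyl bromide to a hydroxy-p-quinone.
- It may also dimerise during isolation.
- Fallback: separate the symmetry-breaking from the oxidation, setting out from 2 and coming back at 3.
- Chelation-controlled mono-demethylation (AlCl3, pyridine, CH2Cl2, reflux) gives the storable 5-bromo-3-methoxybenzene-1,2-diol F2.
- F2 is oxidised under anhydrous conditions (Ag2O, MgSO4, Et2O, rt), filtered, and the solution of 3 is used directly.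

**Step 6.**
- The magnesium alkoxide of 10 may aggregate or precipitate.
- Excess Grignard may enolise the hindered amide, giving low conversion.
- Fallback: form the ketone before any protic group is present, setting out from 8 and coming back at 13.
- Compound 8 is treated with 12 (1.2 equiv, THF, −20 → 0 °C, NH4Cl quench) to give (R)-2-(4-bromo-2,6-dimethoxyphenoxy)-1-(3,4,5-trimethoxyphenyl)propan-1-one F3.
- The side chain is then added last by a base-free Stille coupling with 9 (Pd(PPh3)4, toluene, 100 °C). The ee is checked by chiral HPLC.

## Further compounds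
F1 | step 3 | (S)-2-hydroxy-N-methoxy-N-methylpropanamide | C[C@H](O)C(=O)N(C)OC
F2 | step 2 | 5-bromo-3-methoxybenzene-1,2-diol | COc1cc(Br)cc(O)c1O
F3 | step 6 | (R)-2-(4-bromo-2,6-dimethoxyphenoxy)-1-(3,4,5-trimethoxyphenyl)propan-1-one | COc1cc(C(=O)[C@@H](C)Oc2c(OC)cc(Br)cc2OC)cc(OC)c1OC
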